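## Structural features

Sodwanone B consists of two bicycles joined by a CH2–CH2 chain. The right half, numbered as a naphthalene (C1 to C8a), has ring A as a fully substituted cyclohexa-2,5-dienone (C2=O, enolic OH on C1, methyl on C3, the chain on C4) and ring B as a 2,2-dimethylcyclohexanone (C7=O, gem-dimethyl C8). The two rings share the sp2 carbon C8a and the quaternary, methyl-bearing C4a, which is the only stereocentre of this half (R). The left half, numbered as a 1-benzoxepine (O1 to C9a), is a 2,2-dimethyloxepan-3-one (ring D) trans-fused to a cyclohexane (ring C) with four contiguous stereocentres C9a, C5a, C6 and C7. The C9a–O bond, the angular methyl on C5a, the chain on C6 and the methyl on C7 lie on one face, so the C7 methyl is axial and 1,3-diaxial to the angular methyl. C4a is five bonds from the nearest left-hand stereocentre, so it cannot be set by relay, and creating it in a ring with every position substituted is the real difficulty. Fragile groups are the diosphenol (air, base), the cross-conjugated dienone (dienone–phenol rearrangement in strong acid, retro-Michael cleavage of C4a–C5 in base) and the α-alkoxy ketone of ring D. The key step uses the fact that ring A is a dearomatised para-cresol: C2 is the phenol carbon, C4a lies para to it, and the C4a–C5 bond joins that para carbon to the β-carbon of an enone whose carbonyl is C7.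

## Logic of the disconnections

32 to 31. Only the O–CH2 bond of an acetal on the C1 oxygen is cut. The enol oxygen must be capped through the ring closure, and an acetal is chosen over a methyl ether because it leaves with dilute acid at room temperature. The demand is a cleavage mild enough to cause neither rearrangement of the dienone nor reversal of the ring closure.

31 to 30. The C4a–C5 bond of ring B is cut, which turns ring A into a hexasubstituted phenol and removes ring B and the only right-hand stereocentre. The forward step must choose one face of a planar para carbon by catalyst control alone. It must also prefer the para carbon to the oxygen-bearing ortho carbon, since both lie next to the side arm and both can close a six-membered ring. The oxygen next to the side arm stays capped, because a free OH there could close a seven-membered ether.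

30 to 29 to 28. The free phenol is traced to its silyl ether and the two ketones to two secondary alcohols. One oxidation then makes the oxepanone and the vinyl ketone together, with the phenol still masked. The demand is a desilylation that never generates a phenoxide beside the enone.

28 to 13 and 26. The aryl–CH2 bond is cut, dividing the thirty carbons into 14 and 16. The forward step is an sp3–sp2 coupling at an aryl bromide flanked by two methyl groups, and it must tolerate two free hydroxyl groups.

13 to 12 to 10. The carbinol–vinyl bond is cut, then the aldehyde is traced to a terminal alkene. The aldehyde has no α-hydrogen, so addition is clean.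

10 to 9 to 7 to 6 to 5. The O–Si and O–CH2 bonds are cut, and the free phenol oxygen is traced to a formyl group. The formyl group marks which of the two neighbouring oxygens becomes the free phenol, so the two are told apart without relying on selectivity. The demand is a peracid oxidation of the aldehyde that spares the terminal alkene.

5 to 3 to 1 and 2. The aryl–CMe2 bond is cut as a [3,3] shift of an aryl prenyl ether, then the ether O–CH2 bond. The two ortho positions of 1 are equivalent and para is blocked. The demand is a rearrangement into a position next to a methyl group.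

26 to 25 to 24 to 23. The vinyl group is traced to an aldehyde and a primary alcohol, and the C7 methyl to an exocyclic alkene. Hydrogen must add from the face opposite the angular methyl.

23 to 20. The O1–C2 bond of ring D and the C5a–C6 bond of ring C are cut together, leading back to an open-chain diepoxide with an allylsilane. The forward cascade must run in the endo sense at both tertiary carbons and translate epoxide configuration and alkene geometry into C9a, C5a and C6.

20 to 19 to 18 to 17 to 16. The alcohol is traced to the ester, the C–CH2Si bond to an enol triflate, the two epoxides to two trisubstituted alkenes, and the enol triflate to a β-keto ester. The silylmethyl group must be introduced after epoxidation, and the enol triflate must be Z.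

16 to 14 and 15. The bond between the γ-carbon of the keto ester and the allylic CH2 is cut, giving two commercial materials.

## Other disconnections considered

Alternative 1: The cut is made in the right half at the bond between the ring-fusion sp2 carbon and the quaternary methyl carbon, with ring A contracted to a five-membered 2-methoxy-enone. Enyne A2 with Co2(CO)8 and CO would give hydrindenone A1 by a Pauson–Khand reaction: the alkyne carbon next to CMe2 bonds to the methyl-bearing alkene carbon and CO is inserted between the other two termini.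
- In favour: three C–C bonds and two rings form in one step, the enol-ether oxygen arrives in place, and the quaternary carbon is set relative to the silyloxy stereocentre of A2, which a standard asymmetric method can provide.
- Against: A1 lacks one ring carbon, the C3 methyl and the chain. A one-carbon ring expansion, an alkylation with the left half next to the carbonyl and a dehydrogenation would all follow. A 1,1-disubstituted alkene that must become a quaternary centre is a slow Pauson–Khand partner, the ynol ether is acid-sensitive, and the controlling centre stands in a 1,4-relationship to the new one.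
- Comparison: on stereocontrol the alternative is the equal or the better of the chosen plan, because it needs no catalyst matched to a crowded arene, and it forms more bonds in its key step. On structure and step economy the chosen plan is better, since step 21 delivers the complete right bicycle one step from the target, whereas A1 is at least five steps away.

Alternative 2: The cut is made in the left half at the O1–C2 bond of ring D and the C5a–C6 bond of ring C. Diepoxide A4 with Me3SiOTf would give bicycle A3: the inner epoxide oxygen opens the activated terminal epoxide at its CMe2 carbon, and the allylsilane opens the resulting epoxonium ion at its tertiary carbon.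
- In favour: two rings, the trans fusion and three stereocentres come from epoxide configuration and alkene geometry in one step.
- Against: it says nothing about C4a or the dienone. A4 needs a geometrically defined trisubstituted allylsilane with a two-carbon oxygenated arm, which cannot be present during epoxidation. Oxygen can also close a five-membered ring in competition.
- Comparison: the chosen route uses the same kind of cascade as a supporting step (step 14, 20 to 23), so on mechanism and stereocontrol of the left half the two are equal. A3 already carries the two-carbon arm, which would make steps 16 and 17 unnecessary, and on that point the alternative is better. This is offset by a longer access to A4, which has no counterpart to the short enol-triflate sequence. As the centre of a strategy it would still need a separate answer for the right half, which is what step 21 provides.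

Alternative 3: The cut treats the right half as a saturated decalin and breaks the CMe2–CH bond and the bond from the quaternary methyl carbon to the carbon bearing the chain. Epoxy diene A6, already attached to the ketal-protected left bicycle, would give A5 with Cp2TiCl (trivalent titanium). The epoxide opens to a tertiary radical that closes two six-membered rings in the endo mode, and the last radical ends as an exocyclic alkene.
- In favour: the whole C30 skeleton is in place after one step, and the quaternary carbon is set relative to the epoxide through a chair–chair arrangement, a dependable form of substrate control. The conditions tolerate ether and ketal.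
- Against: A5 is far from the target in oxidation level. Ring A needs two oxygens, two ring double bonds and migration of the exocyclic alkene; ring B needs its ketone; and two of the new stereocentres are later destroyed. The cyclization consumes the finished left half in a step that usually gives moderate yields.
- Comparison: on reliability of stereocontrol at the quaternary carbon the alternative is better than an untested catalyst-controlled dearomatization. On structure and step economy the chosen plan is better, with one step after the key step against about six, and it joins the halves late.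

Key step: step 21

Remarks on the chemistry:
- The sense of induction of the phosphoric acid in step 21 cannot be predicted with confidence; the enantiomer of TRIP that gives 31 is to be used.
- 13 and 28 are carried as mixtures at the carbinol carbon, which becomes a ketone in step 19.

## Route

Step 1
Reactants: 1 4-bromo-3,5-dimethylphenol; 2 prenyl bromide (1-bromo-3-methylbut-2-ene)
Product: 3 2-bromo-1,3-dimethyl-5-[(3-methylbut-2-en-1-yl)oxy]benzene
Conditions: K2CO3, acetone, reflux
Reagents that add atoms: none
Why: Williamson ether synthesis; the phenoxide displaces the primary allylic bromide, and O-alkylation prevails with a carbonate base in a polar aprotic solvent.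

Step 2
Reactants: 3 2-bromo-1,3-dimethyl-5-[(3-methylbut-2-en-1-yl)oxy]benzene
Product: 5 4-bromo-3,5-dimethyl-2-(2-methylbut-3-en-2-yl)phenol, via cyclohexadienone 4 (not isolated)
Conditions: PhNEt2, 190 °C
Reagents that add atoms: none
Why: Aromatic Claisen rearrangement; the [3,3] shift bonds the dimethyl-substituted allyl terminus to an ortho carbon (both are equivalent, para is blocked by bromine) and dienone 4 tautomerises to the phenol. The amine solvent suppresses acid-induced ring closure of the product onto its own oxygen.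

Step 3
Reactants: 5 4-bromo-3,5-dimethyl-2-(2-methylbut-3-en-2-yl)phenol
Product: 6 3-bromo-6-hydroxy-2,4-dimethyl-5-(2-methylbut-3-en-2-yl)benzaldehyde
Conditions: MgCl2, Et3N, (CH2O)n, MeCN, reflux
Reagents that add atoms: formaldehyde (as paraformaldehyde), C=O
Why: Magnesium-phenoxide-directed ortho-formylation; formaldehyde is delivered inside the magnesium chelate to the ortho carbon, here the only ring CH, and a second equivalent oxidises the benzylic alkoxide to the aldehyde.

Step 4
Reactants: 6 3-bromo-6-hydroxy-2,4-dimethyl-5-(2-methylbut-3-en-2-yl)benzaldehyde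
Product: 7 3-bromo-6-(methoxymethoxy)-2,4-dimethyl-5-(2-methylbut-3-en-2-yl)benzaldehyde
Conditions: NaH, MeOCH2Cl, DMF, 0 °C to rt
Reagents that add atoms: chloromethyl methyl ether, COCCl
Why: O-alkylation of the hindered, chelated phenoxide with a reactive chloromethyl ether. The acetal is used because it can later be taken off the enol oxygen with dilute acid.

Step 5
Reactants: 7 3-bromo-6-(methoxymethoxy)-2,4-dimethyl-5-(2-methylbut-3-en-2-yl)benzaldehyde
Product: 9 3-bromo-6-(methoxymethoxy)-2,4-dimethyl-5-(2-methylbut-3-en-2-yl)phenol, via aryl formate 8 (not isolated)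
Conditions: mCPBA, CH2Cl2, 0 °C to rt; then K2CO3, MeOH
Reagents that add atoms: 3-chloroperoxybenzoic acid, OOC(=O)c1cccc(Cl)c1
Why: Baeyer–Villiger (Dakin-type) oxidation; in the peracid adduct of an electron-rich, di-ortho-substituted benzaldehyde the aryl group migrates, and formate 8 is methanolysed in the same flask. A monosubstituted alkene on a quaternary carbon is epoxidised much more slowly than this aldehyde is oxidised.

Step 6
Reactants: 9 3-bromo-6-(methoxymethoxy)-2,4-dimethyl-5-(2-methylbut-3-en-2-yl)phenol
Product: 10 {[3-bromo-6-(methoxymethoxy)-2,4-dimethyl-5-(2-methylbut-3-en-2-yl)phenyl]oxy}tri(propan-2-yl)silane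
Conditions: NaH, i-Pr3SiCl, THF, 0 °C to rt
Reagents that add atoms: chlorotri(propan-2-yl)silane, CC(C)[Si](Cl)(C(C)C)C(C)C
Why: Silylation of the sodium phenoxide; the bulky silyl ether survives periodate, the Grignard reagent and the aqueous base of the coupling, and is later removed by fluoride without touching the acetal.

Step 7
Reactants: 10 {[3-bromo-6-(methoxymethoxy)-2,4-dimethyl-5-(2-methylbut-3-en-2-yl)phenyl]oxy}tri(propan-2-yl)silane
Product: 12 2-[5-bromo-2-(methoxymethoxy)-4,6-dimethyl-3-{[tri(propan-2-yl)silyl]oxy}phenyl]-2-methylpropanal, via diol 11 (not isolated)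
Conditions: OsO4 (2 mol %), NaIO4, 2,6-lutidine, 1,4-dioxane/H2O, rt
Reagents that add atoms: osmium tetroxide, O=[Os](=O)(=O)=O (re-formed by sodium periodate, [Na+].[O-]I(=O)(=O)=O)
Why: Lemieux–Johnson cleavage; OsO4 dihydroxylates the only alkene to diol 11, which NaIO4 cleaves. The aldehyde has no α-hydrogen, and 2,6-lutidine limits over-oxidation.

Step 8
Reactants: 12 2-[5-bromo-2-(methoxymethoxy)-4,6-dimethyl-3-{[tri(propan-2-yl)silyl]oxy}phenyl]-2-methylpropanal
Product: 13 2-[5-bromo-2-(methoxymethoxy)-4,6-dimethyl-3-{[tri(propan-2-yl)silyl]oxy}phenyl]-2-methylpent-4-en-3-ol (racemic)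
Conditions: CH2=CHMgBr, THF, −78 to 0 °C
Reagents that add atoms: vinylmagnesium bromide, C=C[Mg]Br
Why: Grignard addition to a non-enolisable aldehyde; the carbinol centre is formed without control and disappears on oxidation in step 19.

Step 9
Reactants: 14 geranyl bromide ((2E)-1-bromo-3,7-dimethylocta-2,6-diene); 15 methyl acetoacetate
Product: 16 methyl (6E)-7,11-dimethyl-3-oxododeca-6,10-dienoate
Conditions: NaH, then n-BuLi, THF, 0 °C; then 14, 0 °C to rt
Reagents that add atoms: none
Why: γ-Alkylation of the acetoacetate dianion; the more basic terminal carbanion displaces the primary allylic bromide in an SN2 reaction and the E geometry of 14 is kept.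

Step 10
Reactants: 16 methyl (6E)-7,11-dimethyl-3-oxododeca-6,10-dienoate
Product: 17 methyl (2Z,6E)-7,11-dimethyl-3-{[(trifluoromethyl)sulfonyl]oxy}dodeca-2,6,10-trienoate
Conditions: (CF3SO2)2O, aq. LiOH, toluene, 0 °C
Reagents that add atoms: trifluoromethanesulfonic anhydride, O=S(=O)(OS(=O)(=O)C(F)(F)F)C(F)(F)F
Why: O-Sulfonylation of the chelated lithium enolate of the β-keto ester gives the Z enol triflate (OTf cis to the ester). This geometry later places the silylmethyl group cis to the oxygenated carbon.

Step 11
Reactants: 17 methyl (2Z,6E)-7,11-dimethyl-3-{[(trifluoromethyl)sulfonyl]oxy}dodeca-2,6,10-trienoate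
Product: 18 methyl (2Z)-5-[(2S,3S)-3-{2-[(2S)-3,3-dimethyloxiran-2-yl]ethyl}-3-methyloxiran-2-yl]-3-{[(trifluoromethyl)sulfonyl]oxy}pent-2-enoate
Conditions: Shi ketone derived from L-fructose (0.6 equiv), KHSO5 (as 2KHSO5·KHSO4·K2SO4), K2CO3, Bu4NHSO4, MeCN/(MeO)2CH2/aq. Na2B4O7 buffer, 0 °C
Reagents that add atoms: potassium peroxymonosulfate, [K+].[O-]S(=O)(=O)OO
Why: Shi epoxidation; the chiral dioxirane attacks both electron-rich trisubstituted alkenes through the spiro transition state and gives the S,S and S epoxides (the ketone from D-fructose gives the mirror-image sense). The electron-poor enol-triflate alkene does not react. These epoxides fix the absolute configuration of the left bicycle.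

Step 12
Reactants: 18 methyl (2Z)-5-[(2S,3S)-3-{2-[(2S)-3,3-dimethyloxiran-2-yl]ethyl}-3-methyloxiran-2-yl]-3-{[(trifluoromethyl)sulfonyl]oxy}pent-2-enoate
Product: 19 methyl (2Z)-5-[(2S,3S)-3-{2-[(2S)-3,3-dimethyloxiran-2-yl]ethyl}-3-methyloxiran-2-yl]-3-[(trimethylsilyl)methyl]pent-2-enoate
Conditions: Me3SiCH2MgCl, Pd(PPh3)4 (5 mol %), THF, 0 °C to rt
Reagents that add atoms: (trimethylsilyl)methylmagnesium chloride, C[Si](C)(C)C[Mg]Cl
Why: Kumada coupling; oxidative addition of zerovalent palladium to the enol triflate, transmetalation and reductive elimination go with retention of alkene geometry. The bulky Grignard reagent attacks neither the ester nor the trisubstituted epoxides at this temperature.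

Step 13
Reactants: 19 methyl (2Z)-5-[(2S,3S)-3-{2-[(2S)-3,3-dimethyloxiran-2-yl]ethyl}-3-methyloxiran-2-yl]-3-[(trimethylsilyl)methyl]pent-2-enoate
Product: 20 (2Z)-5-[(2S,3S)-3-{2-[(2S)-3,3-dimethyloxiran-2-yl]ethyl}-3-methyloxiran-2-yl]-3-[(trimethylsilyl)methyl]pent-2-en-1-ol
Conditions: i-Bu2AlH, CH2Cl2, −78 °C
Reagents that add atoms: none
Why: 1,2-Reduction of the conjugated ester by the aluminium hydride at low temperature; trisubstituted epoxides and the allylsilane are inert under these conditions.

Step 14
Reactants: 20 (2Z)-5-[(2S,3S)-3-{2-[(2S)-3,3-dimethyloxiran-2-yl]ethyl}-3-methyloxiran-2-yl]-3-[(trimethylsilyl)methyl]pent-2-en-1-ol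
Product: 23 (3S,5aS,6R,9aS)-6-(hydroxymethyl)-2,2,5a-trimethyl-7-methylidenedecahydro-1-benzoxepin-3-ol, via silyl ether 21 (not isolated), via bis-silyl ether 22 (not isolated)
Conditions: Me3SiOTf (3.5 equiv), 2,6-di-tert-butyl-4-methylpyridine, CH2Cl2, −78 °C; then K2CO3, MeOH, rt
Reagents that add atoms: none
Why: Epoxonium cascade ended by an allylsilane; the alcohol is silylated in the flask (21), Me3SiOTf activates the terminal epoxide, the inner epoxide oxygen opens it at the CMe2 carbon, and the bicyclic epoxonium ion is opened with inversion at its tertiary carbon by the allylsilane through a chair. This gives the trans ring fusion and, because the oxygenated arm is trans to the chain on the alkene, an equatorial CH2O group at C6. Loss of the silyl group leaves the exocyclic alkene, and methanolysis of 22 frees both hydroxyl groups.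

Step 15
Reactants: 23 (3S,5aS,6R,9aS)-6-(hydroxymethyl)-2,2,5a-trimethyl-7-methylidenedecahydro-1-benzoxepin-3-ol
Product: 24 (3S,5aS,6R,7R,9aS)-6-(hydroxymethyl)-2,2,5a,7-tetramethyldecahydro-1-benzoxepin-3-ol
Conditions: H2 (1 atm), PtO2, EtOAc, rt
Reagents that add atoms: none
Why: Heterogeneous hydrogenation; the catalyst approaches the exocyclic alkene from the equatorial direction, the face opposite the axial angular methyl on C5a, so the new C7 methyl becomes axial and cis to the angular methyl (7R). PtO2 is preferred to palladium to avoid migration of the double bond.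

Step 16
Reactants: 24 (3S,5aS,6R,7R,9aS)-6-(hydroxymethyl)-2,2,5a,7-tetramethyldecahydro-1-benzoxepin-3-ol
Product: 25 (3S,5aS,6R,7R,9aS)-3-hydroxy-2,2,5a,7-tetramethyldecahydro-1-benzoxepine-6-carbaldehyde
Conditions: TEMPO (10 mol %), PhI(OAc)2, CH2Cl2, rt
Reagents that add atoms: none
Why: Oxoammonium (TEMPO) oxidation is selective for the primary alcohol over the hindered secondary C3 alcohol and stops at the aldehyde.

Step 17
Reactants: 25 (3S,5aS,6R,7R,9aS)-3-hydroxy-2,2,5a,7-tetramethyldecahydro-1-benzoxepine-6-carbaldehyde
Product: 26 (3S,5aS,6R,7R,9aS)-6-ethenyl-2,2,5a,7-tetramethyldecahydro-1-benzoxepin-3-ol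
Conditions: Ph3PCH3Br, KN(SiMe3)2 (2.5 equiv of ylide), THF, −78 to 0 °C
Reagents that add atoms: methyltriphenylphosphonium bromide, C[P+](c1ccccc1)(c1ccccc1)c1ccccc1.[Br-]
Why: Wittig methylenation at low temperature; excess ylide takes up the hydroxyl proton, and the formyl group on C6 already sits in the equatorial position.

Step 18
Reactants: 26 (3S,5aS,6R,7R,9aS)-6-ethenyl-2,2,5a,7-tetramethyldecahydro-1-benzoxepin-3-ol; 13 2-[5-bromo-2-(methoxymethoxy)-4,6-dimethyl-3-{[tri(propan-2-yl)silyl]oxy}phenyl]-2-methylpent-4-en-3-ol
Product: 28 2-[5-{2-[(3S,5aS,6R,7R,9aS)-3-hydroxy-2,2,5a,7-tetramethyldecahydro-1-benzoxepin-6-yl]ethyl}-2-(methoxymethoxy)-4,6-dimethyl-3-{[tri(propan-2-yl)silyl]oxy}phenyl]-2-methylpent-4-en-3-ol (mixture at the carbinol carbon), via alkylborane 27 (not isolated)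
Conditions: 9-BBN (2.5 equiv), THF, rt; then aq. K3PO4; 13, Pd(OAc)2 (5 mol %), SPhos (10 mol %), THF, 65 °C
Reagents that add atoms: none
Why: B-alkyl Suzuki–Miyaura coupling; 9-BBN adds to the terminal alkene at its CH2 end (27), the aqueous base destroys excess borane before the aryl bromide is added, and the bulky electron-rich phosphine allows oxidative addition and transmetalation at the di-ortho-substituted bromide. Both free hydroxyl groups are tolerated.

Step 19
Reactants: 28 2-[5-{2-[(3S,5aS,6R,7R,9aS)-3-hydroxy-2,2,5a,7-tetramethyldecahydro-1-benzoxepin-6-yl]ethyl}-2-(methoxymethoxy)-4,6-dimethyl-3-{[tri(propan-2-yl)silyl]oxy}phenyl]-2-methylpent-4-en-3-ol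
Product: 29 (5aS,6R,7R,9aS)-6-{2-[4-(methoxymethoxy)-2,6-dimethyl-3-(2-methyl-3-oxopent-4-en-2-yl)-5-{[tri(propan-2-yl)silyl]oxy}phenyl]ethyl}-2,2,5a,7-tetramethyloctahydro-1-benzoxepin-3(2H)-one
Conditions: Dess–Martin periodinane (3 equiv), NaHCO3, CH2Cl2, 0 °C to rt
Reagents that add atoms: none
Why: Dess–Martin oxidation turns both secondary alcohols into the oxepanone and the vinyl ketone in one operation and removes the uncontrolled carbinol centre. The phenol is still silylated and is therefore not oxidised.

Step 20
Reactants: 29 (5aS,6R,7R,9aS)-6-{2-[4-(methoxymethoxy)-2,6-dimethyl-3-(2-methyl-3-oxopent-4-en-2-yl)-5-{[tri(propan-2-yl)silyl]oxy}phenyl]ethyl}-2,2,5a,7-tetramethyloctahydro-1-benzoxepin-3(2H)-one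
Product: 30 (5aS,6R,7R,9aS)-6-{2-[3-hydroxy-4-(methoxymethoxy)-2,6-dimethyl-5-(2-methyl-3-oxopent-4-en-2-yl)phenyl]ethyl}-2,2,5a,7-tetramethyloctahydro-1-benzoxepin-3(2H)-one
Conditions: Bu4NF, AcOH (1:1), THF, 0 °C
Reagents that add atoms: none
Why: Fluoride cleaves the aryl silyl ether; acetic acid keeps the phenol protonated so that no phenoxide forms that could cyclise without stereocontrol. The acetal and both ketones are untouched, and 30 is used at once.

Step 21
Reactants: 30 (5aS,6R,7R,9aS)-6-{2-[3-hydroxy-4-(methoxymethoxy)-2,6-dimethyl-5-(2-methyl-3-oxopent-4-en-2-yl)phenyl]ethyl}-2,2,5a,7-tetramethyloctahydro-1-benzoxepin-3(2H)-one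
Product: 31 (4aR)-1-(methoxymethoxy)-3,4a,8,8-tetramethyl-4-{2-[(5aS,6R,7R,9aS)-2,2,5a,7-tetramethyl-3-oxodecahydro-1-benzoxepin-6-yl]ethyl}-5,6-dihydronaphthalene-2,7(4aH,8H)-dione
Conditions: TRIP (10 mol %, enantiomer chosen for 4aR), toluene, 4 Å molecular sieves, 0 °C to rt
Reagents that add atoms: none
Why: Intramolecular conjugate addition of a phenol through its para carbon (alkylative dearomatization); the phosphoric acid donates a hydrogen bond to the enone carbonyl and accepts one from the phenolic OH, the methyl-bearing para carbon attacks the CH2 terminus of the vinyl ketone, and loss of the phenolic proton gives the cross-conjugated dienone. The closest known reactions are base- or acid-promoted para-alkylative dearomatizations of phenols to ring-fused 4,4-disubstituted cyclohexadienones and catalytic asymmetric dearomative conjugate additions of naphthols and phenols. Ring B closes in the 6-endo-trig mode. The new quaternary centre C4a is controlled by the catalyst alone, since the nearest stereocentre is five bonds away; the products are diastereomers, so a minor epimer can be removed by chromatography. Attack through the phenol oxygen would need an eight-membered ring, and the oxygen next to the side arm is capped as an acetal so that it cannot close a seven-membered ether. The tether does not exclude the oxygen-bearing ortho carbon, which can also close a six-membered ring; para attack is expected to prevail because it gives the more stable cross-conjugated dienone and because the para carbon is remote from the catalyst-bound OH and the acetal. Non-basic conditions are used because base opens the way back by retro-Michael cleavage.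

Step 22
Reactants: 31 (4aR)-1-(methoxymethoxy)-3,4a,8,8-tetramethyl-4-{2-[(5aS,6R,7R,9aS)-2,2,5a,7-tetramethyl-3-oxodecahydro-1-benzoxepin-6-yl]ethyl}-5,6-dihydronaphthalene-2,7(4aH,8H)-dione
Product: 32 sodwanone B, (4aR)-1-hydroxy-3,4a,8,8-tetramethyl-4-{2-[(5aS,6R,7R,9aS)-2,2,5a,7-tetramethyl-3-oxodecahydro-1-benzoxepin-6-yl]ethyl}-5,6-dihydronaphthalene-2,7(4aH,8H)-dione
Conditions: 2 M HCl, THF, rt
Reagents that add atoms: none
Why: Acid hydrolysis of the methoxymethyl enol ether; the diosphenol leaves from the protonated acetal and formaldehyde and methanol are released. Dilute acid at room temperature is too mild for a dienone–phenol rearrangement or for opening of ring D.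

## Compound list

1 | 4-bromo-3,5-dimethylphenol | Cc1cc(O)cc(C)c1Br | starting material
2 | prenyl bromide (1-bromo-3-methylbut-2-ene) | CC(C)=CCBr | starting material
3 | 2-bromo-1,3-dimethyl-5-[(3-methylbut-2-en-1-yl)oxy]benzene | Cc1cc(OCC=C(C)C)cc(C)c1Br | intermediate
4 | 4-bromo-3,5-dimethyl-6-(2-methylbut-3-en-2-yl)cyclohexa-2,4-dien-1-one (racemic) | O=C1C=C(C)C(Br)=C(C)C1C(C)(C)C=C | intermediate (not isolated)
5 | 4-bromo-3,5-dimethyl-2-(2-methylbut-3-en-2-yl)phenol | Cc1cc(O)c(C(C)(C)C=C)c(C)c1Br | intermediate
6 | 3-bromo-6-hydroxy-2,4-dimethyl-5-(2-methylbut-3-en-2-yl)benzaldehyde | Cc1c(C=O)c(O)c(C(C)(C)C=C)c(C)c1Br | intermediate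
7 | 3-bromo-6-(methoxymethoxy)-2,4-dimethyl-5-(2-methylbut-3-en-2-yl)benzaldehyde | Cc1c(C=O)c(OCOC)c(C(C)(C)C=C)c(C)c1Br | intermediate
8 | 3-bromo-6-(methoxymethoxy)-2,4-dimethyl-5-(2-methylbut-3-en-2-yl)phenyl formate | Cc1c(OC=O)c(OCOC)c(C(C)(C)C=C)c(C)c1Br | intermediate (not isolated)
9 | 3-bromo-6-(methoxymethoxy)-2,4-dimethyl-5-(2-methylbut-3-en-2-yl)phenol | Cc1c(O)c(OCOC)c(C(C)(C)C=C)c(C)c1Br | intermediate
10 | {[3-bromo-6-(methoxymethoxy)-2,4-dimethyl-5-(2-methylbut-3-en-2-yl)phenyl]oxy}tri(propan-2-yl)silane | Cc1c(O[Si](C(C)C)(C(C)C)C(C)C)c(OCOC)c(C(C)(C)C=C)c(C)c1Br | intermediate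
11 | 3-[5-bromo-2-(methoxymethoxy)-4,6-dimethyl-3-{[tri(propan-2-yl)silyl]oxy}phenyl]-3-methylbutane-1,2-diol (racemic) | Cc1c(O[Si](C(C)C)(C(C)C)C(C)C)c(OCOC)c(C(C)(C)C(O)CO)c(C)c1Br | intermediate (not isolated)
12 | 2-[5-bromo-2-(methoxymethoxy)-4,6-dimethyl-3-{[tri(propan-2-yl)silyl]oxy}phenyl]-2-methylpropanal | Cc1c(O[Si](C(C)C)(C(C)C)C(C)C)c(OCOC)c(C(C)(C)C=O)c(C)c1Br | intermediate
13 | 2-[5-bromo-2-(methoxymethoxy)-4,6-dimethyl-3-{[tri(propan-2-yl)silyl]oxy}phenyl]-2-methylpent-4-en-3-ol (racemic) | Cc1c(O[Si](C(C)C)(C(C)C)C(C)C)c(OCOC)c(C(C)(C)C(O)C=C)c(C)c1Br | intermediate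
14 | geranyl bromide, (2E)-1-bromo-3,7-dimethylocta-2,6-diene | CC(C)=CCC/C(C)=C/CBr | starting material
15 | methyl acetoacetate | COC(=O)CC(C)=O | starting material
16 | methyl (6E)-7,11-dimethyl-3-oxododeca-6,10-dienoate | COC(=O)CC(=O)CC/C=C(\C)CCC=C(C)C | intermediate
17 | methyl (2Z,6E)-7,11-dimethyl-3-{[(trifluoromethyl)sulfonyl]oxy}dodeca-2,6,10-trienoate | COC(=O)/C=C(\OS(=O)(=O)C(F)(F)F)CC/C=C(\C)CCC=C(C)C | intermediate
18 | methyl (2Z)-5-[(2S,3S)-3-{2-[(2S)-3,3-dimethyloxiran-2-yl]ethyl}-3-methyloxiran-2-yl]-3-{[(trifluoromethyl)sulfonyl]oxy}pent-2-enoate | COC(=O)/C=C(\OS(=O)(=O)C(F)(F)F)CC[C@@H]1O[C@@]1(C)CC[C@@H]2OC2(C)C | intermediate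
19 | methyl (2Z)-5-[(2S,3S)-3-{2-[(2S)-3,3-dimethyloxiran-2-yl]ethyl}-3-methyloxiran-2-yl]-3-[(trimethylsilyl)methyl]pent-2-enoate | COC(=O)/C=C(\C[Si](C)(C)C)CC[C@@H]1O[C@@]1(C)CC[C@@H]2OC2(C)C | intermediate
20 | (2Z)-5-[(2S,3S)-3-{2-[(2S)-3,3-dimethyloxiran-2-yl]ethyl}-3-methyloxiran-2-yl]-3-[(trimethylsilyl)methyl]pent-2-en-1-ol | OC/C=C(\C[Si](C)(C)C)CC[C@@H]1O[C@@]1(C)CC[C@@H]2OC2(C)C | intermediate
21 | trimethylsilyl ether of 20 | C[Si](C)(C)OC/C=C(\C[Si](C)(C)C)CC[C@@H]1O[C@@]1(C)CC[C@@H]2OC2(C)C | intermediate (not isolated)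
22 | bis(trimethylsilyl) ether of 23 | C[Si](C)(C)OC[C@@H]2C(=C)CC[C@@H]3OC(C)(C)[C@@H](O[Si](C)(C)C)CC[C@]32C | intermediate (not isolated)
23 | (3S,5aS,6R,9aS)-6-(hydroxymethyl)-2,2,5a-trimethyl-7-methylidenedecahydro-1-benzoxepin-3-ol | OC[C@@H]2C(=C)CC[C@@H]3OC(C)(C)[C@@H](O)CC[C@]32C | intermediate
24 | (3S,5aS,6R,7R,9aS)-6-(hydroxymethyl)-2,2,5a,7-tetramethyldecahydro-1-benzoxepin-3-ol | OC[C@@H]2[C@H](C)CC[C@@H]3OC(C)(C)[C@@H](O)CC[C@]32C | intermediate
25 | (3S,5aS,6R,7R,9aS)-3-hydroxy-2,2,5a,7-tetramethyldecahydro-1-benzoxepine-6-carbaldehyde | O=C[C@@H]2[C@H](C)CC[C@@H]3OC(C)(C)[C@@H](O)CC[C@]32C | intermediate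
26 | (3S,5aS,6R,7R,9aS)-6-ethenyl-2,2,5a,7-tetramethyldecahydro-1-benzoxepin-3-ol | C=C[C@@H]2[C@H](C)CC[C@@H]3OC(C)(C)[C@@H](O)CC[C@]32C | intermediate
27 | 9-{2-[(3S,5aS,6R,7R,9aS)-3-hydroxy-2,2,5a,7-tetramethyldecahydro-1-benzoxepin-6-yl]ethyl}-9-borabicyclo[3.3.1]nonane | C1CCC2CCCC1B2CC[C@@H]3[C@H](C)CC[C@@H]4OC(C)(C)[C@@H](O)CC[C@]43C | intermediate (not isolated)
28 | 2-[5-{2-[(3S,5aS,6R,7R,9aS)-3-hydroxy-2,2,5a,7-tetramethyldecahydro-1-benzoxepin-6-yl]ethyl}-2-(methoxymethoxy)-4,6-dimethyl-3-{[tri(propan-2-yl)silyl]oxy}phenyl]-2-methylpent-4-en-3-ol (mixture at the carbinol carbon) | Cc1c(O[Si](C(C)C)(C(C)C)C(C)C)c(OCOC)c(C(C)(C)C(O)C=C)c(C)c1CC[C@@H]2[C@H](C)CC[C@@H]3OC(C)(C)[C@@H](O)CC[C@]32C | intermediate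
29 | (5aS,6R,7R,9aS)-6-{2-[4-(methoxymethoxy)-2,6-dimethyl-3-(2-methyl-3-oxopent-4-en-2-yl)-5-{[tri(propan-2-yl)silyl]oxy}phenyl]ethyl}-2,2,5a,7-tetramethyloctahydro-1-benzoxepin-3(2H)-one | Cc1c(O[Si](C(C)C)(C(C)C)C(C)C)c(OCOC)c(C(C)(C)C(=O)C=C)c(C)c1CC[C@@H]2[C@H](C)CC[C@@H]3OC(C)(C)C(=O)CC[C@]32C | intermediate
30 | (5aS,6R,7R,9aS)-6-{2-[3-hydroxy-4-(methoxymethoxy)-2,6-dimethyl-5-(2-methyl-3-oxopent-4-en-2-yl)phenyl]ethyl}-2,2,5a,7-tetramethyloctahydro-1-benzoxepin-3(2H)-one | Cc1c(O)c(OCOC)c(C(C)(C)C(=O)C=C)c(C)c1CC[C@@H]2[C@H](C)CC[C@@H]3OC(C)(C)C(=O)CC[C@]32C | intermediate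
31 | (4aR)-1-(methoxymethoxy)-3,4a,8,8-tetramethyl-4-{2-[(5aS,6R,7R,9aS)-2,2,5a,7-tetramethyl-3-oxodecahydro-1-benzoxepin-6-yl]ethyl}-5,6-dihydronaphthalene-2,7(4aH,8H)-dione | CC1=C(CC[C@@H]2[C@H](C)CC[C@@H]3OC(C)(C)C(=O)CC[C@]32C)[C@@]2(C)CCC(=O)C(C)(C)C2=C(OCOC)C1=O | intermediate
32 | sodwanone B | CC1=C(CC[C@@H]2[C@H](C)CC[C@@H]3OC(C)(C)C(=O)CC[C@]32C)[C@@]2(C)CCC(=O)C(C)(C)C2=C(O)C1=O | target

## Step count and least certain steps

Total: 22 steps (steps 1–8 for the arene, 9–17 for the left bicycle, 18–22 after the union). Longest linear sequence: 14 steps (steps 9 to 22).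

**Step 21 (key step).** Three things may go wrong. The catalyst may discriminate poorly between the two faces of the para carbon of a phenol with no free position. Ring closure may go through the oxygen-bearing ortho carbon. The closure may be slow or reverse by retro-Michael cleavage. Fallback: starting from 30, the ring is closed without a chiral catalyst by catalytic DBU in CH2Cl2 at room temperature, which equilibrates the phenol with the para adducts and drains any less stable ortho adduct. This should give 31 together with its C4a epimer, (4aS)-1-(methoxymethoxy) dienone F1. The two are diastereomers and are separated by preparative HPLC, and F1 is returned to the same base for re-equilibration. The sequence comes back to the route at 31.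

**Step 14.** Oxygen may close a five-membered ring when the inner epoxide is activated first. The allylic silyloxy group may be lost together with the silyl group to give a diene. An activated epoxide may rearrange to a carbonyl compound. Fallback: the rings are made one at a time from a mono-epoxide, setting out from 15.
- Commercial geraniol undergoes Sharpless asymmetric epoxidation (Ti(OiPr)4, L-(+)-diethyl tartrate, t-BuOOH, CH2Cl2, −20 °C) to the epoxy alcohol F2.
- F2 is converted into its triflate F3 ((CF3SO2)2O, 2,6-lutidine, −78 °C), which alkylates the dianion of 15 to give the epoxy keto ester F4.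
- The operations of steps 10, 12 and 13 then give the enol triflate F5, the allylsilane ester F6 and the allylic alcohol F7.
- Me3SiOTf with in-flask silylation closes ring C by epoxide–allylsilane cyclization, with no second oxygen nucleophile present, to the monocyclic diol F8.
- Shi epoxidation (ketone from L-fructose) of the trisubstituted side-chain alkene, which reacts much faster than the 1,1-disubstituted exocyclic alkene, gives the epoxy diol F9.
- Camphorsulfonic acid in CH2Cl2 closes ring D by opening the epoxide at its tertiary carbon.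

The sequence comes back to the route at 23 and is three steps longer.

**Step 2.** The shift into a position next to a methyl group may be slow, and at the temperature needed the product may rearrange further or close a ring onto its own oxygen. Fallback: the gem-dimethyl group is built by enolate methylation after an unhindered allyl Claisen rearrangement, setting out from 1.
- Allyl bromide and K2CO3 give the allyl ether F10, which rearranges at 190 °C to the allylphenol F11.
- Ozonolysis (O3, then Me2S) gives the cyclic hemiacetal F12, and TEMPO with PhI(OAc)2 gives the lactone F13.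
- NaH and MeI give the dimethyl lactone F14, and i-Bu2AlH at −78 °C gives the lactol F15.
- Methylenetriphenylphosphorane converts F15 into the phenol with the 2-methylbut-3-en-2-yl group.

The sequence comes back to the route at 5.

**Step 5.** The peracid may epoxidise the terminal alkene in competition with the aldehyde, or hydrogen may migrate instead of aryl to give a benzoic acid. Fallback: the aldehyde is oxidised while the neighbouring phenol is free, and the two oxygens are told apart by steric hindrance, setting out from 6.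
- Dakin oxidation (H2O2, NaOH) gives the catechol F16.
- i-Pr3SiCl with imidazole silylates the hydroxyl group remote from the tertiary alkyl group to give the mono-silyl ether F17.
- MeOCH2Cl with i-Pr2NEt caps the hindered hydroxyl group.

The sequence comes back to the route at 10.

## Further compounds

F1 | step 21 | (4aS)-1-(methoxymethoxy)-3,4a,8,8-tetramethyl-4-{2-[(5aS,6R,7R,9aS)-2,2,5a,7-tetramethyl-3-oxodecahydro-1-benzoxepin-6-yl]ethyl}-5,6-dihydronaphthalene-2,7(4aH,8H)-dione | CC1=C(CC[C@@H]2[C@H](C)CC[C@@H]3OC(C)(C)C(=O)CC[C@]32C)[C@]2(C)CCC(=O)C(C)(C)C2=C(OCOC)C1=O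
F2 | step 14 | [(2S,3S)-3-methyl-3-(4-methylpent-3-en-1-yl)oxiran-2-yl]methanol | OC[C@@H]1O[C@@]1(C)CCC=C(C)C
F3 | step 14 | [(2S,3S)-3-methyl-3-(4-methylpent-3-en-1-yl)oxiran-2-yl]methyl trifluoromethanesulfonate | FC(F)(F)S(=O)(=O)OC[C@@H]1O[C@@]1(C)CCC=C(C)C
F4 | step 14 | methyl 5-[(2S,3S)-3-methyl-3-(4-methylpent-3-en-1-yl)oxiran-2-yl]-3-oxopentanoate | COC(=O)CC(=O)CC[C@@H]1O[C@@]1(C)CCC=C(C)C
F5 | step 14 | methyl (2Z)-5-[(2S,3S)-3-methyl-3-(4-methylpent-3-en-1-yl)oxiran-2-yl]-3-{[(trifluoromethyl)sulfonyl]oxy}pent-2-enoate | COC(=O)/C=C(\OS(=O)(=O)C(F)(F)F)CC[C@@H]1O[C@@]1(C)CCC=C(C)C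
F6 | step 14 | methyl (2Z)-5-[(2S,3S)-3-methyl-3-(4-methylpent-3-en-1-yl)oxiran-2-yl]-3-[(trimethylsilyl)methyl]pent-2-enoate | COC(=O)/C=C(\C[Si](C)(C)C)CC[C@@H]1O[C@@]1(C)CCC=C(C)C
F7 | step 14 | (2Z)-5-[(2S,3S)-3-methyl-3-(4-methylpent-3-en-1-yl)oxiran-2-yl]-3-[(trimethylsilyl)methyl]pent-2-en-1-ol | OC/C=C(\C[Si](C)(C)C)CC[C@@H]1O[C@@]1(C)CCC=C(C)C
F8 | step 14 | (1S,2S,3R)-3-(hydroxymethyl)-2-methyl-4-methylidene-2-(4-methylpent-3-en-1-yl)cyclohexan-1-ol | OC[C@@H]1C(=C)CC[C@H](O)[C@@]1(C)CCC=C(C)C
F9 | step 14 | (1S,2S,3R)-2-{2-[(2S)-3,3-dimethyloxiran-2-yl]ethyl}-3-(hydroxymethyl)-2-methyl-4-methylidenecyclohexan-1-ol | OC[C@@H]1C(=C)CC[C@H](O)[C@@]1(C)CC[C@@H]2OC2(C)C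
F10 | step 2 | 2-bromo-1,3-dimethyl-5-(prop-2-en-1-yloxy)benzene | Cc1cc(OCC=C)cc(C)c1Br
F11 | step 2 | 4-bromo-3,5-dimethyl-2-(prop-2-en-1-yl)phenol | Cc1cc(O)c(CC=C)c(C)c1Br
F12 | step 2 | 5-bromo-4,6-dimethyl-2,3-dihydro-1-benzofuran-2-ol | Cc1cc2OC(O)Cc2c(C)c1Br
F13 | step 2 | 5-bromo-4,6-dimethyl-1-benzofuran-2(3H)-one | Cc1cc2OC(=O)Cc2c(C)c1Br
F14 | step 2 | 5-bromo-3,3,4,6-tetramethyl-1-benzofuran-2(3H)-one | Cc1cc2OC(=O)C(C)(C)c2c(C)c1Br
F15 | step 2 | 5-bromo-3,3,4,6-tetramethyl-2,3-dihydro-1-benzofuran-2-ol | Cc1cc2OC(O)C(C)(C)c2c(C)c1Br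
F16 | step 5 | 4-bromo-3,5-dimethyl-6-(2-methylbut-3-en-2-yl)benzene-1,2-diol | Cc1c(O)c(O)c(C(C)(C)C=C)c(C)c1Br
F17 | step 5 | 4-bromo-3,5-dimethyl-6-(2-methylbut-3-en-2-yl)-2-{[tri(propan-2-yl)silyl]oxy}phenol | Cc1c(O[Si](C(C)C)(C(C)C)C(C)C)c(O)c(C(C)(C)C=C)c(C)c1Br
A1 | alternative 1 | (5S,7aR)-5-{[tert-butyl(dimethyl)silyl]oxy}-3-methoxy-4,4,7a-trimethyl-1,4,5,6,7,7a-hexahydro-2H-inden-2-one | COC1=C2C(C)(C)[C@@H](O[Si](C)(C)C(C)(C)C)CC[C@]2(C)CC1=O
A2 | alternative 1 | tert-butyl{[(4S)-1-methoxy-3,3,7-trimethyloct-7-en-1-yn-4-yl]oxy}dimethylsilane | COC#CC(C)(C)[C@@H](O[Si](C)(C)C(C)(C)C)CCC(C)=C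
A3 | alternative 2 | 2-[(3S,5aS,6R,9aS)-3-hydroxy-2,2,5a-trimethyl-7-methylidenedecahydro-1-benzoxepin-6-yl]ethyl 2,2-dimethylpropanoate | CC(C)(C)C(=O)OCC[C@@H]2C(=C)CC[C@@H]3OC(C)(C)[C@@H](O)CC[C@]32C
A4 | alternative 2 | (3Z)-6-[(2S,3S)-3-{2-[(2S)-3,3-dimethyloxiran-2-yl]ethyl}-3-methyloxiran-2-yl]-4-[(trimethylsilyl)methyl]hex-3-en-1-yl 2,2-dimethylpropanoate | CC(C)(C)C(=O)OCC/C=C(\C[Si](C)(C)C)CC[C@@H]1O[C@@]1(C)CC[C@@H]2OC2(C)C
A5 | alternative 3 | (2S,4aR,5S,8aR)-1,1,4a-trimethyl-6-methylidene-5-{2-[(5aS,6R,7R,9aS)-2,2,5a,7-tetramethyloctahydro-2H-spiro[1-benzoxepine-3,2'-[1,3]dioxolan]-6-yl]ethyl}decahydronaphthalen-2-ol | C=C1CC[C@H]4C(C)(C)[C@@H](O)CC[C@]4(C)[C@H]1CC[C@@H]2[C@H](C)CC[C@@H]3OC(C)(C)C5(OCCO5)CC[C@]32C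
A6 | alternative 3 | (5aS,6R,7R,9aS)-6-{(3E,7E)-10-[(2S)-3,3-dimethyloxiran-2-yl]-4,8-dimethyldeca-3,7-dien-1-yl}-2,2,5a,7-tetramethyloctahydro-2H-spiro[1-benzoxepine-3,2'-[1,3]dioxolane] | CC1(C)O[C@H]1CC/C(C)=C/CC/C(C)=C/CC[C@@H]2[C@H](C)CC[C@@H]3OC(C)(C)C4(OCCO4)CC[C@]32C
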